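**Retrosynthetic overview**

- The strategy rests on ring A: its oxygens at C5, C7 and C8a sit meta to one another (phloroglucinol pattern), and C4, C3 and C2 continue the same alternating carbonyl chain. Only the C8 hydroxyl falls outside this pattern, so it is added last by para-hydroxylation (Elbs) of the 5-hydroxyflavone.
- Ring C (O1–C2) is disconnected to a 2,6-dihydroxyaryl 1,3-diketone. Its two ortho hydroxyls are equivalent, so acid cyclodehydration can give only one flavone.
- Ring A (C4a–C8a) is disconnected by an intramolecular Claisen condensation of a linear polyketide methyl ester, released in the flask from a 4-methoxy-2-pyranone by Mg(OMe)2. The pyranone supplies C5, C6, C7, C8, C8a and the C7 methoxy group.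
- The pyranone precursor comes from two Claisen acylations: C3–C2 by aroylation of a ketone dianion, and C4a–C4 by acylation of the lithiated 6-methylpyranone.
- Ring order: pyranone and ring B are bought, ring A is closed next, then ring C, and the C8–O bond is made last.

Key step: step 3

Remark: the CH(OMe) carbon between two carbonyls in the key-step precursor, its ring-opened form and its product is a stereocenter only in the keto drawing. It epimerizes by enolization and becomes sp2 in ring C, so these compounds are handled as racemates. The LiN(iPr)2 and Mg(OMe)2 are taken as commercial solutions.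

**Route**

Step 1
Reactants: 1 4-methoxy-6-methyl-2H-pyran-2-one; 2 methyl methoxyacetate
Product: 4 4-methoxy-6-(3-methoxy-2-oxopropyl)-2H-pyran-2-one, via lithiated pyranone 3 (not isolated)
Conditions: 1 (2.1 equiv), LiN(iPr)2 (2.1 equiv), THF, −78 °C; then 2 (1.0 equiv), −78 → −30 °C; 1 M HCl
Reagents that add atoms: none
Why: LiN(iPr)2 deprotonates the C6 methyl group of the vinylogous ester 1 to give 3, which is C-acylated by the activated α-alkoxy ester 2 in a crossed Claisen condensation, the second equivalent of 3 storing the more acidic product as its enolate so that neither free amide base nor a second addition interferes.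

Step 2
Reactants: 4 4-methoxy-6-(3-methoxy-2-oxopropyl)-2H-pyran-2-one; 5 methyl 2,3,4-trimethoxybenzoate
Product: 7 4-methoxy-6-[3-methoxy-2,4-dioxo-4-(2,3,4-trimethoxyphenyl)butyl]-2H-pyran-2-one (racemic), via dilithio dianion 6 (not isolated)
Conditions: LiN(iPr)2 (3.3 equiv), THF, −78 → −20 °C; then 5 (1.1 equiv), −20 °C → rt; 1 M HCl, 0 °C
Reagents that add atoms: none
Why: Deprotonation of 4 first at the pyranone-flanked methylene and then at the methoxy-bearing α' carbon gives dianion 6, which should react with the non-enolizable ester 5 at its last-formed, more basic terminal carbon (γ-acylation of a β-dicarbonyl-type dianion, a Claisen condensation), the third equivalent of base taking up the acidic proton of the new 1,3-diketone.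

Step 3
Reactants: 7 4-methoxy-6-[3-methoxy-2,4-dioxo-4-(2,3,4-trimethoxyphenyl)butyl]-2H-pyran-2-one
Product: 9 1-(2,6-dihydroxy-4-methoxyphenyl)-2-methoxy-3-(2,3,4-trimethoxyphenyl)propane-1,3-dione (racemic), via ring-opened methyl ester 8 (not isolated)
Conditions: Mg(OMe)2 (8 equiv), MeOH, reflux, Ar; then cold 1 M HCl
Reagents that add atoms: none
Why: Methoxide adds to the lactone carbonyl (future C8a) of 7 and the ring opens to the magnesium-chelated polyketide methyl ester 8, in which the ester and the C6 methylene remain on the same side of the C7=C8 bond; the carbanion at C4a, flanked by the C4 and C5 carbonyls, then attacks the ester carbon, the methoxide taken up is expelled again, and enolization aromatizes the ring. The closest known reaction type is the Mg(OMe)2-mediated recyclization of 4-methoxy-6-(2-oxoalkyl)-2-pyranones to acylphloroglucinol monomethyl ethers, an intramolecular Claisen (Dieckmann-type) condensation. Ring A closes in the 6-exo-trig mode by formation of C4a–C8a. No stereocenter is created, and the CH(OMe) carbon stays labile. The step needs Claisen closure in preference to aldol closure onto a ketone (C8 to C4 or C6 to C2), γ-pyrone formation and retro-Claisen loss of the aroyl group; chelation of the β-dicarbonyl enolates by divalent magnesium lowers the electrophilicity of every ketone carbon and leaves the unchelated ester as the acceptor, while the cis geometry inherited from the pyranone holds C8a next to C4a.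

Step 4
Reactants: 9 1-(2,6-dihydroxy-4-methoxyphenyl)-2-methoxy-3-(2,3,4-trimethoxyphenyl)propane-1,3-dione
Product: 11 5-hydroxy-3,7-dimethoxy-2-(2,3,4-trimethoxyphenyl)-4H-chromen-4-one, via 2-hydroxyflavanone hemiketal 10 (not isolated)
Conditions: H2SO4 (cat.), AcOH, 95 °C
Reagents that add atoms: none
Why: Acid-catalysed cyclodehydration of an o-hydroxyaryl 1,3-diketone (the closing stage of a Baker–Venkataraman flavone synthesis): a phenolic hydroxyl adds to the aroyl carbonyl to give hemiketal 10, which loses water to the pyranone ring C, and because the two ortho hydroxyls of 9 are equivalent by symmetry only one flavone can form, the other hydroxyl becoming the chelated 5-OH.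

Step 5
Reactants: 11 5-hydroxy-3,7-dimethoxy-2-(2,3,4-trimethoxyphenyl)-4H-chromen-4-one
Product: 13 5,8-dihydroxy-3,7-dimethoxy-2-(2,3,4-trimethoxyphenyl)-4H-chromen-4-one, via potassium aryl sulfate 12 (not isolated)
Conditions: K2S2O8 (1.3 equiv), aq. KOH, pyridine, 0 °C → rt; HCl to pH 4, unchanged 11 removed by extraction; then conc. HCl, Na2SO3, 85 °C, 30 min
Reagents that add atoms: potassium peroxodisulfate K2S2O8, [K+].[K+].[O-]S(=O)(=O)OOS(=O)(=O)[O-]
Why: Elbs persulfate oxidation: the 5-phenolate attacks the peroxide oxygen through C8, its only free para position (further activated by the C7 methoxy and O1), to give sulfate 12, which resists further oxidation in alkali and is then cleaved at the S–O bond by brief acid hydrolysis under sulfite to free the C8 hydroxyl.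

**Compound list**

1 | 4-methoxy-6-methyl-2H-pyran-2-one | COc1cc(C)oc(=O)c1 | starting material
2 | methyl methoxyacetate | COCC(=O)OC | starting material
3 | 6-(lithiomethyl)-4-methoxy-2H-pyran-2-one (lithiated pyranone, drawn C-lithiated) | [Li]Cc1cc(OC)cc(=O)o1 | intermediate
4 | 4-methoxy-6-(3-methoxy-2-oxopropyl)-2H-pyran-2-one | COCC(=O)Cc1cc(OC)cc(=O)o1 | intermediate
5 | methyl 2,3,4-trimethoxybenzoate | COC(=O)c1ccc(OC)c(OC)c1OC | starting material
6 | 1,3-dilithio derivative of 4 (dianion at the two carbons flanking the ketone, drawn C-lithiated) | COC([Li])C(=O)C([Li])c1cc(OC)cc(=O)o1 | intermediate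
7 | 4-methoxy-6-[3-methoxy-2,4-dioxo-4-(2,3,4-trimethoxyphenyl)butyl]-2H-pyran-2-one (racemic) | COc1cc(CC(=O)C(OC)C(=O)c2ccc(OC)c(OC)c2OC)oc(=O)c1 | intermediate
8 | methyl (2E)-3,8-dimethoxy-5,7,9-trioxo-9-(2,3,4-trimethoxyphenyl)non-2-enoate (racemic; ester carbon and C4 methylene cis; present as magnesium enolates) | COC(=O)/C=C(OC)\CC(=O)CC(=O)C(OC)C(=O)c1ccc(OC)c(OC)c1OC | intermediate
9 | 1-(2,6-dihydroxy-4-methoxyphenyl)-2-methoxy-3-(2,3,4-trimethoxyphenyl)propane-1,3-dione (racemic) | COc1cc(O)c(C(=O)C(OC)C(=O)c2ccc(OC)c(OC)c2OC)c(O)c1 | intermediate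
10 | 2,5-dihydroxy-3,7-dimethoxy-2-(2,3,4-trimethoxyphenyl)-2,3-dihydro-4H-chromen-4-one (racemic mixture of diastereomers) | COc1cc(O)c2C(=O)C(OC)C(O)(c3ccc(OC)c(OC)c3OC)Oc2c1 | intermediate
11 | 5-hydroxy-3,7-dimethoxy-2-(2,3,4-trimethoxyphenyl)-4H-chromen-4-one | COc1cc(O)c2c(=O)c(OC)c(-c3ccc(OC)c(OC)c3OC)oc2c1 | intermediate
12 | potassium 5-hydroxy-3,7-dimethoxy-4-oxo-2-(2,3,4-trimethoxyphenyl)-4H-chromen-8-yl sulfate | COc1ccc(-c2oc3c(OS(=O)(=O)[O-])c(OC)cc(O)c3c(=O)c2OC)c(OC)c1OC.[K+] | intermediate
13 | 5,8-dihydroxy-3,7-dimethoxy-2-(2,3,4-trimethoxyphenyl)-4H-chromen-4-one (5,8-dihydroxy-3,7,2',3',4'-pentamethoxyflavone) | COc1ccc(-c2oc3c(O)c(OC)cc(O)c3c(=O)c2OC)c(OC)c1OC | target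

**Step count**

Total step count: 5
Longest linear sequence: 5 steps (1 → 4 → 7 → 9 → 11 → 13)

**Steps most likely to fail**

Step 3. The opened chain may fold the wrong way. The additional aroyl ketone offers a second aldol acceptor and a retro-Claisen exit, so closure onto a ketone carbon or loss of the aroyl group may outrun Claisen closure onto the ester. The fallback sets out from 4 and returns at 9. The same Mg(OMe)2 recyclization (MeOH, reflux) is run one stage earlier on 4, which carries only the single side-chain ketone and belongs to the plain 6-(2-oxoalkyl)pyranone class. This should give 1-(2,6-dihydroxy-4-methoxyphenyl)-2-methoxyethanone F1. The C2–C3 bond is then made on the finished ring A: the lithium polyanion of F1 (LiN(SiMe3)2, 4.5 equiv, THF, −78 °C) is C-aroylated with commercial 2,3,4-trimethoxybenzoyl chloride (1 equiv). Any O-aroylated material should be carried on to the diketone by Baker–Venkataraman acyl transfer under the excess base. Acidic work-up should deliver 9.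

Step 2. The dianion may add too slowly to the electron-rich, ortho-substituted ester carbonyl, so that proton exchange and decay of the dianion on warming outrun C–C bond formation. The fallback sets out from 4 and returns at 7. Dianion 6 is generated as before and trapped at −78 °C with the far more electrophilic 2,3,4-trimethoxybenzaldehyde in an aldol addition, whose alkoxide product carries no new acidic proton. This should give 6-[4-hydroxy-3-methoxy-2-oxo-4-(2,3,4-trimethoxyphenyl)butyl]-4-methoxy-2H-pyran-2-one F2 as a racemic mixture of diastereomers. Oxidation of the β-hydroxy ketone with Dess–Martin periodinane (CH2Cl2, NaHCO3, 0 °C → rt) should converge both diastereomers on 7.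

Step 5. Conversion may be low and the material may degrade. The chelated 5-hydroxyl reacts sluggishly with persulfate, and long exposure to alkali and oxidant can erode ring C. The fallback sets out from 11 and returns at 13. It replaces ionic para-sulfation by radical oxidation under near-neutral conditions. Teuber oxidation of 11 with potassium nitrosodisulfonate ON(SO3K)2 (2.5 equiv, KH2PO4 buffer, aqueous acetone, rt) should give 3,7-dimethoxy-2-(2,3,4-trimethoxyphenyl)-4H-chromene-4,5,8-trione F3. Reduction of this quinone with Na2S2O4 (water/EtOAc, rt) should give the hydroquinone 13.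

**Further compounds**

F1 | step 3 | 1-(2,6-dihydroxy-4-methoxyphenyl)-2-methoxyethanone | COCC(=O)c1c(O)cc(OC)cc1O
F2 | step 2 | 6-[4-hydroxy-3-methoxy-2-oxo-4-(2,3,4-trimethoxyphenyl)butyl]-4-methoxy-2H-pyran-2-one (racemic mixture of diastereomers) | COc1cc(CC(=O)C(OC)C(O)c2ccc(OC)c(OC)c2OC)oc(=O)c1
F3 | step 5 | 3,7-dimethoxy-2-(2,3,4-trimethoxyphenyl)-4H-chromene-4,5,8-trione | COC1=CC(=O)C2=C(C1=O)OC(=C(OC)C2=O)c1ccc(OC)c(OC)c1OC
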